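The C8–C9 oxirane on the seven-membered ring is read as a masked trisubstituted C8=C9 olefin flanked by the CH2 groups C7 and C10, so the cycloheptane is disconnected across C8=C9 by ring-closing metathesis. Daucane numbering is used (C1 quaternary ring-fusion carbon, C5 ring-fusion CH, C6 ester carbinol, C4 isopropyl carbinol). The precursor is a monocyclic cyclopentane diol bearing an allyl group on C1 and, trans to it on C5, a 1-hydroxy-3-methylbut-3-enyl chain. One operation closes the trans-fused hydroazulene and places the olefin for α-face epoxidation. The cyclopentane stereocentres come from asymmetric conjugate methylation (C1), an anti aldol (C5, C6) and isopropyl addition (C4).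

Key step: step 6

Remark: the oxirane is treated as a functional group on the carbocyclic daucane skeleton; it is installed by epoxidation once the bicyclic carbon framework is complete.

Step 1
Reactants: 1 3-ethoxycyclopent-2-en-1-one; 2 allylmagnesium bromide
Product: 4 3-(prop-2-en-1-yl)cyclopent-2-en-1-one, via bromomagnesium 1-allyl-3-ethoxycyclopent-2-en-1-olate 3 (not isolated)
Conditions: THF, 0 °C; then 1 M aq. HCl, 0 °C, short contact
Reagents that add atoms: none
Why: Stork–Danheiser transposition, in which 1,2-addition of the Grignard reagent to the vinylogous ester and acid-promoted ionisation with loss of ethanol give the β-allyl enone without any stereocentre.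

Step 2
Reactants: 4 3-(prop-2-en-1-yl)cyclopent-2-en-1-one; 5 trimethylaluminium
Product: 7 trimethyl{[(3R)-3-methyl-3-(prop-2-en-1-yl)cyclopent-1-en-1-yl]oxy}silane, via dimethylaluminium enolate 6 (not isolated)
Conditions: Me3Al, Cu(O2CC4H3S) (copper thiophene-2-carboxylate, 2 mol%), chiral phosphoramidite L* (4 mol%; 6-{bis[1-(naphthalen-2-yl)ethyl]amino}dibenzo[d,f][1,3,2]dioxaphosphepine, enantiomer chosen to give the 3R centre), Et2O, −30 °C; then Me3SiOTf, THF, −30 → 0 °C
Reagents that add atoms: trimethylsilyl trifluoromethanesulfonate, C[Si](C)(C)OS(=O)(=O)C(F)(F)F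
Why: Copper-catalysed asymmetric conjugate addition of methyl to the β-carbon of the enone, in which the chiral phosphoramidite–copper complex selects the enone face and sets the quaternary centre C1 (R), while O-silylation of the aluminium enolate stores the C4=C5 enolate regiochemistry needed for bond formation at C5.

Step 3
Reactants: 8 3-methylbut-3-en-1-ol
Product: 9 3-methylbut-3-enal
Conditions: Dess–Martin periodinane, NaHCO3, CH2Cl2, 0 °C; filtered through a short silica pad, kept cold and used at once
Reagents that add atoms: none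
Why: Dess–Martin oxidation under buffered, non-basic conditions should convert the primary alcohol into the β,γ-unsaturated aldehyde without migration of the 1,1-disubstituted double bond into conjugation.

Step 4
Reactants: 7 trimethyl{[(3R)-3-methyl-3-(prop-2-en-1-yl)cyclopent-1-en-1-yl]oxy}silane; 9 3-methylbut-3-enal
Product: 12 (2S,3R)-2-[(1S)-1-hydroxy-3-methylbut-3-en-1-yl]-3-methyl-3-(prop-2-en-1-yl)cyclopentan-1-one, via lithium enolate 10 (not isolated), via chlorozinc enolate 11 (not isolated)
Conditions: MeLi, THF, 0 °C; ZnCl2, −78 °C; then 9, −78 → −20 °C; aq. NH4Cl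
Reagents that add atoms: none
Why: Regiospecific enolate generation by Si–O cleavage followed by a Zimmerman–Traxler aldol addition, in which the ring-constrained E-enolate should give the anti aldol (C5/C6) through a chair transition state and the aldehyde should approach C5 anti to the larger allyl group on C1 (syn to methyl), placing the two olefinic chains trans.

Step 5
Reactants: 12 (2S,3R)-2-[(1S)-1-hydroxy-3-methylbut-3-en-1-yl]-3-methyl-3-(prop-2-en-1-yl)cyclopentan-1-one; 13 isopropylmagnesium chloride
Product: 14 (1R,2S,3R)-2-[(1S)-1-hydroxy-3-methylbut-3-en-1-yl]-3-methyl-1-(propan-2-yl)-3-(prop-2-en-1-yl)cyclopentan-1-ol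
Conditions: i-PrMgCl, anhydrous CeCl3, THF, −78 → 0 °C; aq. NH4Cl
Reagents that add atoms: none
Why: Organocerium 1,2-addition, in which the weakly basic isopropylcerium reagent should add to the hindered, enolisable ketone without retro-aldol of the aldolate and attack C4 from the α face, anti to the adjacent C5 side chain and its metal chelate, which sets the tertiary carbinol with the 4β-hydroxyl.

Step 6
Reactants: 14 (1R,2S,3R)-2-[(1S)-1-hydroxy-3-methylbut-3-en-1-yl]-3-methyl-1-(propan-2-yl)-3-(prop-2-en-1-yl)cyclopentan-1-ol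
Product: 15 jaeschkeanadiol, (3R,3aS,4S,8aR)-6,8a-dimethyl-3-(propan-2-yl)-1,2,3,3a,4,5,8,8a-octahydroazulene-3,4-diol
Conditions: second-generation Grubbs catalyst RuCl2(=CHPh)(PCy3)(H2IMes) (5 mol%), CH2Cl2 (0.005 M), 40 °C
Reagents that add atoms: none
Why: Ring-closing olefin metathesis: the ruthenium benzylidene loads onto the unhindered monosubstituted allyl olefin on C1, and the resulting alkylidene undergoes intramolecular [2+2] cycloaddition and cycloreversion with the 1,1-disubstituted olefin of the C5 chain, expelling ethene and forming the C8=C9 bond. The closest known reaction type is the metathesis closure of trisubstituted cycloheptenes used for hydroazulene sesquiterpenes. The one ring formed is the seven-membered carbocycle, closed by metathesis between C8 and C9, with the endocyclic olefin necessarily cis. No new stereocentre is created, because the trans ring fusion is already fixed by the C1 and C5 configurations of 14. The selectivity needed is cyclisation over intermolecular dimerisation at the allyl group; it is secured by the vicinal trans placement of both chains on the cyclopentane, the gem-dialkyl effect of the quaternary C1, high dilution and the reversibility of the unproductive cross-metathesis.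

Step 7
Reactants: 15 jaeschkeanadiol; 16 4-methoxybenzoyl chloride
Product: 17 (3R,3aS,4S,8aR)-3-hydroxy-6,8a-dimethyl-3-(propan-2-yl)-1,2,3,3a,4,5,8,8a-octahydroazulen-4-yl 4-methoxybenzoate
Conditions: Et3N, DMAP (cat.), CH2Cl2, 0 °C → rt
Reagents that add atoms: none
Why: DMAP-catalysed acylation, in which the secondary C6 hydroxyl should react while the hindered tertiary C4 hydroxyl next to the isopropyl group stays free, and no stereocentre is touched.

Step 8
Reactants: 17 (3R,3aS,4S,8aR)-3-hydroxy-6,8a-dimethyl-3-(propan-2-yl)-1,2,3,3a,4,5,8,8a-octahydroazulen-4-yl 4-methoxybenzoate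
Product: 18 target, 8α,9α-epoxyjaeschkeanadiol 6-(4-methoxybenzoate) (daucane numbering 1R,4R,5S,6S,8R,9S; oxirane oxygen cis to H-5 and to the ester oxygen, trans to the C1 methyl)
Conditions: mCPBA, NaHCO3, CH2Cl2, 0 °C
Reagents that add atoms: meta-chloroperoxybenzoic acid, OOC(=O)c1cccc(Cl)c1
Why: Prilezhaev epoxidation of the only olefin, in which the peracid should approach C8=C9 from the α face, opposite the axial C1 methyl on the homoallylic ring-fusion carbon (the equatorial C6 ester does not shield that face), setting C8 and C9 together.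

Compound list
1 | 3-ethoxycyclopent-2-en-1-one | CCOC1=CC(=O)CC1 | starting material
2 | allylmagnesium bromide | C=CC[Mg]Br | starting material
3 | bromomagnesium 1-allyl-3-ethoxycyclopent-2-en-1-olate | CCOC1=CC(CC=C)(O[Mg]Br)CC1 | intermediate
4 | 3-(prop-2-en-1-yl)cyclopent-2-en-1-one | C=CCC1=CC(=O)CC1 | intermediate
5 | trimethylaluminium | C[Al](C)C | starting material
6 | dimethylaluminium (3R)-3-methyl-3-(prop-2-en-1-yl)cyclopent-1-en-1-olate | C=CC[C@@]1(C)CCC(O[Al](C)C)=C1 | intermediate
7 | trimethyl{[(3R)-3-methyl-3-(prop-2-en-1-yl)cyclopent-1-en-1-yl]oxy}silane | C=CC[C@@]1(C)CCC(O[Si](C)(C)C)=C1 | intermediate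
8 | 3-methylbut-3-en-1-ol | C=C(C)CCO | starting material
9 | 3-methylbut-3-enal | C=C(C)CC=O | intermediate
10 | lithium (3R)-3-methyl-3-(prop-2-en-1-yl)cyclopent-1-en-1-olate | C=CC[C@@]1(C)CCC(O[Li])=C1 | intermediate
11 | chlorozinc (3R)-3-methyl-3-(prop-2-en-1-yl)cyclopent-1-en-1-olate | C=CC[C@@]1(C)CCC(O[Zn]Cl)=C1 | intermediate
12 | (2S,3R)-2-[(1S)-1-hydroxy-3-methylbut-3-en-1-yl]-3-methyl-3-(prop-2-en-1-yl)cyclopentan-1-one | C=C(C)C[C@H](O)[C@@H]1[C@@](C)(CC=C)CCC1=O | intermediate
13 | isopropylmagnesium chloride | CC(C)[Mg]Cl | starting material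
14 | (1R,2S,3R)-2-[(1S)-1-hydroxy-3-methylbut-3-en-1-yl]-3-methyl-1-(propan-2-yl)-3-(prop-2-en-1-yl)cyclopentan-1-ol | C=C(C)C[C@H](O)[C@@H]1[C@@](C)(CC=C)CC[C@@]1(O)C(C)C | intermediate
15 | jaeschkeanadiol, (3R,3aS,4S,8aR)-6,8a-dimethyl-3-(propan-2-yl)-1,2,3,3a,4,5,8,8a-octahydroazulene-3,4-diol | O[C@H]1CC(C)=CC[C@@]2(C)CC[C@@](O)(C(C)C)[C@H]12 | intermediate
16 | 4-methoxybenzoyl chloride | COc1ccc(C(Cl)=O)cc1 | starting material
17 | (3R,3aS,4S,8aR)-3-hydroxy-6,8a-dimethyl-3-(propan-2-yl)-1,2,3,3a,4,5,8,8a-octahydroazulen-4-yl 4-methoxybenzoate | COc1ccc(C(=O)O[C@H]2CC(C)=CC[C@@]3(C)CC[C@@](O)(C(C)C)[C@H]23)cc1 | intermediate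
18 | 8α,9α-epoxyjaeschkeanadiol 6-(4-methoxybenzoate) | COc1ccc(C(=O)O[C@H]2C[C@@]3(C)O[C@H]3C[C@@]3(C)CC[C@@](O)(C(C)C)[C@H]23)cc1 | target

Total step count: 8. Longest linear sequence: 7 steps (steps 1, 2, 4, 5, 6, 7, 8 from 3-ethoxycyclopent-2-en-1-one); step 3 is a one-step side branch.

Steps most likely to fail

Step 4. The basic enolate may deprotonate the β,γ-unsaturated aldehyde or move its double bond into conjugation faster than it adds, which costs material and erodes the kinetic anti and trans selectivity. Fallback: setting out from 7, the zinc enolate is generated as before and added to the non-isomerisable masked keto aldehyde (2-methyl-1,3-dioxolan-2-yl)acetaldehyde F1 (from commercial ethyl (2-methyl-1,3-dioxolan-2-yl)acetate with i-Bu2AlH, CH2Cl2, −78 °C) to give the anti aldol ketal F2. Addition of i-PrMgCl/CeCl3 as in step 5 gives the ketal diol F3, and pyridinium tosylate in aqueous acetone releases the methyl ketone diol F4. Wittig methylenation (Ph3P=CH2 in excess, THF, 0 °C) then installs the 1,1-disubstituted olefin, and the route is rejoined at 14.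

Step 5. Enolisation, β-hydride reduction of the hindered ketone or retro-aldol cleavage of the metal aldolate may compete with addition. Fallback: setting out from 12, the C6 hydroxyl is silylated (Et3SiOTf, 2,6-lutidine, CH2Cl2, −78 °C) to the triethylsilyl ether F5, which cannot form an aldolate. Isopropyllithium with CeCl3 (THF, −78 °C) should add from the α face to give the silyl ether tertiary alcohol F6, and Bu4NF in THF removes the silyl group, rejoining the route at 14.

Step 8. The peracid may not discriminate the two olefin faces well enough under purely steric control. Fallback: setting out from 15, hydroxyl-directed epoxidation (VO(acac)2, t-BuOOH, CH2Cl2, 0 °C) uses the homoallylic 6α-hydroxyl to deliver oxygen to the α face and should give the epoxy diol F7. Selective acylation of its secondary hydroxyl with 4-methoxybenzoic anhydride, DMAP and Et3N rejoins the route at 18.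

Further compounds
F1 | step 4 | (2-methyl-1,3-dioxolan-2-yl)acetaldehyde | CC1(CC=O)OCCO1
F2 | step 4 | (2S,3R)-2-[(1S)-1-hydroxy-2-(2-methyl-1,3-dioxolan-2-yl)ethyl]-3-methyl-3-(prop-2-en-1-yl)cyclopentan-1-one | CC1(C[C@H](O)[C@@H]2[C@@](C)(CC=C)CCC2=O)OCCO1
F3 | step 4 | (1R,2S,3R)-2-[(1S)-1-hydroxy-2-(2-methyl-1,3-dioxolan-2-yl)ethyl]-3-methyl-1-(propan-2-yl)-3-(prop-2-en-1-yl)cyclopentan-1-ol | CC1(C[C@H](O)[C@@H]2[C@@](C)(CC=C)CC[C@@]2(O)C(C)C)OCCO1
F4 | step 4 | (4S)-4-hydroxy-4-[(1S,2R,5R)-2-hydroxy-5-methyl-2-(propan-2-yl)-5-(prop-2-en-1-yl)cyclopentyl]butan-2-one | CC(=O)C[C@H](O)[C@@H]1[C@@](C)(CC=C)CC[C@@]1(O)C(C)C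
F5 | step 5 | (2S,3R)-3-methyl-2-{(1S)-3-methyl-1-[(triethylsilyl)oxy]but-3-en-1-yl}-3-(prop-2-en-1-yl)cyclopentan-1-one | C=C(C)C[C@H](O[Si](CC)(CC)CC)[C@@H]1[C@@](C)(CC=C)CCC1=O
F6 | step 5 | (1R,2S,3R)-3-methyl-2-{(1S)-3-methyl-1-[(triethylsilyl)oxy]but-3-en-1-yl}-1-(propan-2-yl)-3-(prop-2-en-1-yl)cyclopentan-1-ol | C=C(C)C[C@H](O[Si](CC)(CC)CC)[C@@H]1[C@@](C)(CC=C)CC[C@@]1(O)C(C)C
F7 | step 8 | 8α,9α-epoxyjaeschkeanadiol | O[C@H]1C[C@@]2(C)O[C@H]2C[C@@]2(C)CC[C@@](O)(C(C)C)[C@H]12
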